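The runs are simulated from invented constants.

The easy mistake with this flask was to see more partner B than substrate and to expect the substrate to go.

| flask | substrate | partner A | partner B | protic impurity | remark | time |
|---|---|---|---|---|---|---|
| south-west | 0.17 M | 0.076 M | 0.204 M | 0.017 M | run made earlier |  |
| north-west | 0.17 M | 0.31 M | 0.204 M | 0.017 M | run made earlier |  |
| flask | 0.17 M | 0.153 M | 0.204 M | 0.0170 M |  | 2.5 h |

| run | time / min | substrate / % | product / % |
|---|---|---|---|
| south-west | 10.0 | 61.0 | 23.1 |
| south-west | 30.0 | 43.2 | 39.7 |
| south-west | 60.0 | 36.7 | 44.3 |
| south-west | 80.0 | 36.6 | 43.8 |
| south-west | 120 | 35.6 | 44.7 |
| north-west | 25.0 | 92.7 | 7.3 |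
| north-west | 50.0 | 92.5 | 8.6 |
| north-west | 80.0 | 92.0 | 7.2 |
| north-west | 90.0 | 92.1 | 8.2 |
| north-west | 120 | 92.2 | 7.7 |

(standard deviation of a reading: 0.5 percentage points)

- which holds at 2.5 h: what has brought the reaction to rest, or that it has not come to rest (it is still moving / the partner A has run out first / all of the substrate has reacted / the partner B has run out first)
- part of the substrate gone at 2.5 h
- the product standing at 2.5 h, as a percentage of the substrate charged

- a reading or a percentage of product counts all its forms, free or not
- the reaction counts as stopped when no species that holds the substrate changes by six tenths of a point or more over the second half of the time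

My rule of thumb was a budget. I assumed that each partner B is taken by one substrate, one partner A or one protic impurity, which leaves 0.187 M usable in the flask, and that partner A is served first, so the substrate gets the surplus. In the south-west run that surplus was 0.111 M and the last reading showed 0.109 M of substrate lost. The ratio of partner A to usable partner B marks the border, because the surplus turns negative when that ratio passes one: it was 0.406 there, but 1.66 in the north-west run, where substrate was lost all the same, and 0.818 in the flask.

So I let the two compete, assuming each falls in proportion to itself. The selectivity factor, the logarithm of the fraction of substrate left over that of partner A left, read 0.0988 from the last substrate reading of the north-west run, with the partner A left taken from the budget. By the budget the substrate loss in the flask equals the surplus, 0.0340 M, plus the partner A left over. Taking that surplus as the loss gave 0.0160 M of partner A left, which pointed to a loss of 0.0500 M. The mean of the two, 0.0420 M, gave 0.00866 M and returned 0.0427 M, so I committed to 25.1 % lost. I booked that as product too, since the partner A taken exceeds the substrate lost.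

The forecast said 25 % gone, 24.5 % product and that the partner B has run out first, on the words “Activated A is in excess, so all of that becomes product”.

The flask gave 24.3 % gone and 24.3 % product at 2.5 h, and the partner B has run out first.

    substrate + partner B → open intermediate (k = 0.0110 /M/s)
    partner B + partner A → second intermediate (k = 0.120 /M/s)
    open intermediate + second intermediate → product (k = 0.0540 /M/s)
    crystals ⇌ product, rate k4*(cs4 - [product]) while solid is left; crystals form when [product] > cs4 (solubility = 0.110 M, k = 0.130 /s)
    partner B + protic impurity → quenched reagent (k = 0.200 /M/s)

Partner B, the limiting reagent, stood at 0 % of its charge at 2.50 h, with partner A at 4.8 %. From that partner A, the selectivity factor gave 74.1 % of the substrate left, and the flask held 76 %. A neighbouring flask, like this one but charged with 0.082 M of partner B, kept 58 % of its partner A, from which the same factor gave 94.8 %, and its substrate stood at 95 %.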